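## Retrosynthetic overview

1. Target ⇒ tri-O-protected decalin ketone (one-pot removal of two O-methyl groups and one O-benzyl group); its C-2 centre ⇒ the C-2 epimer by kinetic enolate protonation.
2. That epimer ⇒ acyclic (2E,4E,10Z,12E)-tetraenone by an inverse-electron-demand intramolecular Diels–Alder reaction. Ring B (cyclohexane) and ring A (cyclohexene) of the decalin form together in this step; the pyridine ring is bought and unmasked to the pyridone last.
3. Tetraenone ⇒ 3-lithio-2,4-dimethoxy-5-arylpyridine (Suzuki coupling, directed metalation) + tetraenyl Weinreb amide.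
4. Weinreb amide ⇒ HWE on an (E)-enal ⇐ SeO2 oxidation of a (Z,E)-diene ⇐ Z-selective Wittig reaction of the (S)-citronellyl ylide with crotonaldehyde. (S)-Citronellyl bromide supplies the only purchased stereocentre.

Assumption: the configuration is read literally from the SMILES, i.e. a (1S,2S,4aS,7S,8aR)-decalin with trans ring fusion, H-1, H-2, H-7 and H-8a on one face and H-4a on the other (propenyl cis to C-8 and cis to the acyl group), so the dienophile must be a Z-alkene.

## Route

Step 1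
Reactants: 1 (S)-(+)-citronellyl bromide [(6S)-8-bromo-2,6-dimethyloct-2-ene]
Product: 2 [(3S)-3,7-dimethyloct-6-en-1-yl]triphenylphosphonium bromide
Conditions: PPh3 (1.1 equiv), MeCN, reflux, 36 h; triturate with Et2O
Reagents that add atoms: triphenylphosphine, c1ccc(cc1)P(c1ccccc1)c1ccccc1
Why: SN2 quaternisation of the primary bromide by the phosphine gives the Wittig salt and leaves the remote stereocentre and the trisubstituted alkene untouched.

Step 2
Reactants: 2 [(3S)-3,7-dimethyloct-6-en-1-yl]triphenylphosphonium bromide; 3 (E)-but-2-enal (crotonaldehyde)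
Product: 5 (2E,4Z,7S)-7,11-dimethyldodeca-2,4,10-triene, via phosphorus ylide 4 (not isolated)
Conditions: NaN(SiMe3)2 (1.05 equiv), THF, −78 → 0 °C; then 3, −78 °C → rt; AgNO3-impregnated SiO2 removes the minor 4E isomer
Reagents that add atoms: none
Why: Lithium-free Wittig olefination of a non-stabilised ylide with an enal goes through the kinetically favoured cis-oxaphosphetane, so the new C4=C5 bond is Z while the E bond of crotonaldehyde is carried over unchanged.

Step 3
Reactants: 5 (2E,4Z,7S)-7,11-dimethyldodeca-2,4,10-triene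
Product: 7 (2E,6S,8Z,10E)-2,6-dimethyldodeca-2,8,10-trienal, via allylic alcohol 6 (not isolated)
Conditions: SeO2 (0.3 equiv), t-BuOOH (2.5 equiv), salicylic acid (0.1 equiv), CH2Cl2, 0 °C → rt; filter; MnO2 (10 equiv), CH2Cl2, rt
Reagents that add atoms: selenium dioxide, O=[Se]=O; tert-butyl hydroperoxide, CC(C)(C)OO (terminal oxidant that restores SeO2)
Why: In this Riley allylic oxidation the ene reaction of SeO2 picks the most electron-rich trisubstituted alkene and the following [2,3]-sigmatropic shift puts oxygen on the E-methyl group only, after which MnO2 oxidises the allylic alcohol to the (E)-enal without touching the diene.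

Step 4
Reactants: 7 (2E,6S,8Z,10E)-2,6-dimethyldodeca-2,8,10-trienal; 8 diethyl {2-[methoxy(methyl)amino]-2-oxoethyl}phosphonate
Product: 10 (2E,4E,8S,10Z,12E)-N-methoxy-N,4,8-trimethyltetradeca-2,4,10,12-tetraenamide, via sodium phosphonate carbanion 9 (not isolated)
Conditions: NaH (1.2 equiv), 8 (1.2 equiv), THF, 0 °C; then 7, 0 °C → rt
Reagents that add atoms: none
Why: Horner–Wadsworth–Emmons olefination with a stabilised phosphonate anion gives the new C2=C3 bond E under equilibrating oxaphosphetane formation, completing the (2E,4E)-dienoyl unit.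

Step 5
Reactants: 11 5-bromo-2,4-dimethoxypyridine; 12 [4-(benzyloxy)phenyl]boronic acid
Product: 13 5-[4-(benzyloxy)phenyl]-2,4-dimethoxypyridine
Conditions: Pd(PPh3)4 (5 mol %), K2CO3 (2.5 equiv), 1,4-dioxane/H2O (4:1), 90 °C
Reagents that add atoms: none
Why: Suzuki–Miyaura cross-coupling (oxidative addition into C–Br, transmetalation of the boronate, reductive elimination) joins the two aromatic rings, and all three ethers are inert to it.

Step 6
Reactants: 13 5-[4-(benzyloxy)phenyl]-2,4-dimethoxypyridine; 10 (2E,4E,8S,10Z,12E)-N-methoxy-N,4,8-trimethyltetradeca-2,4,10,12-tetraenamide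
Product: 16 (2E,4E,8S,10Z,12E)-1-{5-[4-(benzyloxy)phenyl]-2,4-dimethoxypyridin-3-yl}-4,8-dimethyltetradeca-2,4,10,12-tetraen-1-one, via 3-lithiopyridine 14 (not isolated), via tetrahedral lithium adduct 15 (not isolated)
Conditions: 2,2,6,6-tetramethylpiperidine (1.25 equiv), n-BuLi (1.2 equiv), THF, −78 → 0 °C; 13 (1.3 equiv), −78 → −40 °C, 1 h; 10 (1.0 equiv), −78 → −30 °C; sat. aq. NH4Cl at −78 °C
Reagents that add atoms: none
Why: Directed ortho-metalation occurs at C-3, the position flanked by both methoxy groups, and acyl substitution on the Weinreb amide stops at the chelated tetrahedral adduct until work-up, so the dienone is never exposed to the aryllithium.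

Step 7
Reactants: 16 (2E,4E,8S,10Z,12E)-1-{5-[4-(benzyloxy)phenyl]-2,4-dimethoxypyridin-3-yl}-4,8-dimethyltetradeca-2,4,10,12-tetraen-1-one
Product: 17 {5-[4-(benzyloxy)phenyl]-2,4-dimethoxypyridin-3-yl}{(1S,2R,4aS,7S,8aR)-4,7-dimethyl-1-[(1E)-prop-1-en-1-yl]-1,2,4a,5,6,7,8,8a-octahydronaphthalen-2-yl}methanone
Conditions: toluene (0.01 M), 2,6-di-tert-butyl-4-methylphenol (5 mol %), 135 °C, sealed tube, 24–48 h
Reagents that add atoms: none
Why: In this thermal inverse-electron-demand intramolecular Diels–Alder reaction the dienone is the 4π partner and the Z-alkene the 2π partner (the Z,E-diene cannot reach the s-cis geometry to compete as a diene); the chair tether with the C-7 methyl equatorial and the diene methyl next to the tether, which disfavours the cis-fused transition state, give the trans-decalin with H-7 and H-8a cis, the Z-alkene puts the propenyl group cis to C-8, and the E,E-diene puts the acyl group on the face of C-5 (H-2 cis to H-4a).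

Step 8
Reactants: 17 {5-[4-(benzyloxy)phenyl]-2,4-dimethoxypyridin-3-yl}{(1S,2R,4aS,7S,8aR)-4,7-dimethyl-1-[(1E)-prop-1-en-1-yl]-1,2,4a,5,6,7,8,8a-octahydronaphthalen-2-yl}methanone
Product: 19 {5-[4-(benzyloxy)phenyl]-2,4-dimethoxypyridin-3-yl}{(1S,2S,4aS,7S,8aR)-4,7-dimethyl-1-[(1E)-prop-1-en-1-yl]-1,2,4a,5,6,7,8,8a-octahydronaphthalen-2-yl}methanone, via potassium dienolate 18 (not isolated)
Conditions: KN(SiMe3)2 (1.2 equiv), THF, −78 → −40 °C, 1 h; recool to −78 °C; AcOH (5 equiv) in THF added fast; pH 7 buffer work-up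
Reagents that add atoms: none
Why: Deprotonation to the dienolate and kinetic α-protonation at −78 °C along the axial trajectory on the face opposite the axial propenyl group inverts C-2 and keeps the ring alkene out of conjugation (contra-thermodynamic enolate protonation).

Step 9
Reactants: 19 {5-[4-(benzyloxy)phenyl]-2,4-dimethoxypyridin-3-yl}{(1S,2S,4aS,7S,8aR)-4,7-dimethyl-1-[(1E)-prop-1-en-1-yl]-1,2,4a,5,6,7,8,8a-octahydronaphthalen-2-yl}methanone
Product: 21 4-hydroxy-5-(4-hydroxyphenyl)-3-{[(1S,2S,4aS,7S,8aR)-4,7-dimethyl-1-[(1E)-prop-1-en-1-yl]-1,2,4a,5,6,7,8,8a-octahydronaphthalen-2-yl]carbonyl}pyridin-2(1H)-one (CNP0267724.3), via tris(trimethylsilyl) ether 20 (not isolated)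
Conditions: Me3SiCl (6 equiv), NaI (6 equiv), MeCN/CH2Cl2, 0 °C → rt, dark; MeOH, 0 °C; aq. Na2S2O3 wash
Reagents that add atoms: none
Why: Me3SiI made in situ silylates the pyridine nitrogen, the ketone oxygen and the benzyl ether oxygen, iodide then removes both methyl groups and the benzyl group by SN2 (silyl iodide ether cleavage), and methanolysis of the silyl ethers frees the 4-hydroxy-2-pyridone and the phenol without base, so C-2 is not disturbed.

## Compound list

1 | (S)-(+)-citronellyl bromide, (6S)-8-bromo-2,6-dimethyloct-2-ene | BrCC[C@@H](C)CCC=C(C)C | starting material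
2 | [(3S)-3,7-dimethyloct-6-en-1-yl]triphenylphosphonium bromide | [Br-].c1ccccc1[P+](c1ccccc1)(c1ccccc1)CC[C@@H](C)CCC=C(C)C | intermediate
3 | (E)-but-2-enal (crotonaldehyde) | C/C=C/C=O | starting material
4 | [(3S)-3,7-dimethyloct-6-en-1-ylidene]triphenylphosphorane (ylide) | c1ccccc1P(c1ccccc1)(c1ccccc1)=CC[C@@H](C)CCC=C(C)C | intermediate
5 | (2E,4Z,7S)-7,11-dimethyldodeca-2,4,10-triene | C/C=C/C=C\C[C@@H](C)CCC=C(C)C | intermediate
6 | (2E,6S,8Z,10E)-2,6-dimethyldodeca-2,8,10-trien-1-ol | C/C=C/C=C\C[C@@H](C)CC/C=C(C)/CO | intermediate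
7 | (2E,6S,8Z,10E)-2,6-dimethyldodeca-2,8,10-trienal | C/C=C/C=C\C[C@@H](C)CC/C=C(C)/C=O | intermediate
8 | diethyl {2-[methoxy(methyl)amino]-2-oxoethyl}phosphonate | CCOP(=O)(CC(=O)N(C)OC)OCC | starting material
9 | sodium salt of the α-carbanion of 8 | CCOP(=O)(OCC)[CH-]C(=O)N(C)OC.[Na+] | intermediate
10 | (2E,4E,8S,10Z,12E)-N-methoxy-N,4,8-trimethyltetradeca-2,4,10,12-tetraenamide | C/C=C/C=C\C[C@@H](C)CC/C=C(C)/C=C/C(=O)N(C)OC | intermediate
11 | 5-bromo-2,4-dimethoxypyridine | COc1cc(OC)c(Br)cn1 | starting material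
12 | [4-(benzyloxy)phenyl]boronic acid | OB(O)c1ccc(OCc2ccccc2)cc1 | starting material
13 | 5-[4-(benzyloxy)phenyl]-2,4-dimethoxypyridine | COc1cc(OC)c(-c2ccc(OCc3ccccc3)cc2)cn1 | intermediate
14 | {5-[4-(benzyloxy)phenyl]-2,4-dimethoxypyridin-3-yl}lithium | [Li]c1c(OC)ncc(-c2ccc(OCc3ccccc3)cc2)c1OC | intermediate
15 | lithium alkoxide adduct of 14 to the amide carbonyl of 10 (mixture at the new carbon) | C/C=C/C=C\C[C@@H](C)CC/C=C(C)/C=C/C(O[Li])(N(C)OC)c1c(OC)ncc(-c2ccc(OCc3ccccc3)cc2)c1OC | intermediate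
16 | (2E,4E,8S,10Z,12E)-1-{5-[4-(benzyloxy)phenyl]-2,4-dimethoxypyridin-3-yl}-4,8-dimethyltetradeca-2,4,10,12-tetraen-1-one | C/C=C/C=C\C[C@@H](C)CC/C=C(C)/C=C/C(=O)c1c(OC)ncc(-c2ccc(OCc3ccccc3)cc2)c1OC | intermediate
17 | {5-[4-(benzyloxy)phenyl]-2,4-dimethoxypyridin-3-yl}{(1S,2R,4aS,7S,8aR)-4,7-dimethyl-1-[(1E)-prop-1-en-1-yl]-1,2,4a,5,6,7,8,8a-octahydronaphthalen-2-yl}methanone | C/C=C/[C@H]1[C@H]2C[C@@H](C)CC[C@@H]2C(C)=C[C@@H]1C(=O)c1c(OC)ncc(-c2ccc(OCc3ccccc3)cc2)c1OC | intermediate
18 | potassium dienolate of 17 (C-2 planar) | C/C=C/[C@H]1[C@H]2C[C@@H](C)CC[C@@H]2C(C)=CC1=C([O-])c1c(OC)ncc(-c2ccc(OCc3ccccc3)cc2)c1OC.[K+] | intermediate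
19 | {5-[4-(benzyloxy)phenyl]-2,4-dimethoxypyridin-3-yl}{(1S,2S,4aS,7S,8aR)-4,7-dimethyl-1-[(1E)-prop-1-en-1-yl]-1,2,4a,5,6,7,8,8a-octahydronaphthalen-2-yl}methanone | C/C=C/[C@H]1[C@H]2C[C@@H](C)CC[C@@H]2C(C)=C[C@H]1C(=O)c1c(OC)ncc(-c2ccc(OCc3ccccc3)cc2)c1OC | intermediate
20 | tris(trimethylsilyl) ether of 21 (2-O, 4-O and phenol O silylated) | C/C=C/[C@H]1[C@H]2C[C@@H](C)CC[C@@H]2C(C)=C[C@H]1C(=O)c1c(O[Si](C)(C)C)ncc(-c2ccc(O[Si](C)(C)C)cc2)c1O[Si](C)(C)C | intermediate
21 | 4-hydroxy-5-(4-hydroxyphenyl)-3-{[(1S,2S,4aS,7S,8aR)-4,7-dimethyl-1-[(1E)-prop-1-en-1-yl]-1,2,4a,5,6,7,8,8a-octahydronaphthalen-2-yl]carbonyl}pyridin-2(1H)-one | C/C=C/[C@H]1[C@H]2C[C@@H](C)CC[C@@H]2C(C)=C[C@H]1C(=O)c1c(O)c(-c2ccc(O)cc2)c[nH]c1=O | target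

## Step count and risks

Total step count: 9. Longest linear sequence: 8 steps (1 → 2 → 5 → 7 → 10 → 16 → 17 → 19 → 21; step 5 is the side branch).

The three steps most likely to fail:

Step 7 (cycloaddition). The Z-dienophile reacts slowly, the Z,E-diene can drift by a [1,5]-hydrogen shift on long heating, and some cis-fused adduct may form. The fallback sets out from 10 and comes back at 17, moving the cycloaddition ahead of the fragment coupling. Reduction of 10 with i-Bu2AlH (THF, −78 °C) gives (2E,4E,8S,10Z,12E)-4,8-dimethyltetradeca-2,4,10,12-tetraenal F1. This small dienal, whose formyl group can be activated with Me2AlCl (CH2Cl2, −40 → 0 °C) or simply heated in toluene at 110 °C, is cyclised to the decalin aldehyde F2. Addition of 14 (made from 13 as in step 6) gives the carbinol F3 as a mixture at the carbinol carbon, and Dess–Martin periodinane oxidises it to 17. Any C-2 epimerisation of F2 is harmless because step 8 resets that centre.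

Step 8 (C-2 inversion). Deprotonation of the hindered ketone may be slow, or protonation may not be face-selective. The fallback sets out from 17 and comes back at 21, replacing kinetic by thermodynamic control after unmasking. Compound 17 is dealkylated with Me3SiCl/NaI exactly as in step 9 to give the C-2 epimer of the target F4. This is equilibrated at C-2 with Et3N or DBU in MeOH at rt to 40 °C; the ring alkene should stay out of conjugation because the ketone is tied up in the hydrogen-bonded vinylogous acid. The position of this equilibrium is not predictable with confidence, so 21 is separated by HPLC and recovered F4 is recycled.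

Step 9 (global dealkylation). HI or benzyl iodide formed alongside the silyloxypyridine could attack the alkenes or N-alkylate. The fallback sets out from 19 and comes back at 21 in two orthogonal stages. LiI (EtOAc, 70 °C, then dilute acid) removes the two pyridine O-methyl groups by SN2 on the activated vinylogous ester and imidate positions and gives the O-benzyl pyridone F5. BCl3 with pentamethylbenzene as cation scavenger (CH2Cl2, −78 °C) then removes the benzyl group without acid strong enough to touch the alkenes or C-2.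

## Further compounds

F1 | step 7 | (2E,4E,8S,10Z,12E)-4,8-dimethyltetradeca-2,4,10,12-tetraenal | C/C=C/C=C\C[C@@H](C)CC/C=C(C)/C=C/C=O
F2 | step 7 | (1S,2R,4aS,7S,8aR)-4,7-dimethyl-1-[(1E)-prop-1-en-1-yl]-1,2,4a,5,6,7,8,8a-octahydronaphthalene-2-carbaldehyde | C/C=C/[C@H]1[C@H]2C[C@@H](C)CC[C@@H]2C(C)=C[C@@H]1C=O
F3 | step 7 | {5-[4-(benzyloxy)phenyl]-2,4-dimethoxypyridin-3-yl}{(1S,2R,4aS,7S,8aR)-4,7-dimethyl-1-[(1E)-prop-1-en-1-yl]-1,2,4a,5,6,7,8,8a-octahydronaphthalen-2-yl}methanol (both carbinol epimers) | C/C=C/[C@H]1[C@H]2C[C@@H](C)CC[C@@H]2C(C)=C[C@@H]1C(O)c1c(OC)ncc(-c2ccc(OCc3ccccc3)cc2)c1OC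
F4 | step 8 | 4-hydroxy-5-(4-hydroxyphenyl)-3-{[(1S,2R,4aS,7S,8aR)-4,7-dimethyl-1-[(1E)-prop-1-en-1-yl]-1,2,4a,5,6,7,8,8a-octahydronaphthalen-2-yl]carbonyl}pyridin-2(1H)-one | C/C=C/[C@H]1[C@H]2C[C@@H](C)CC[C@@H]2C(C)=C[C@@H]1C(=O)c1c(O)c(-c2ccc(O)cc2)c[nH]c1=O
F5 | step 9 | 5-[4-(benzyloxy)phenyl]-4-hydroxy-3-{[(1S,2S,4aS,7S,8aR)-4,7-dimethyl-1-[(1E)-prop-1-en-1-yl]-1,2,4a,5,6,7,8,8a-octahydronaphthalen-2-yl]carbonyl}pyridin-2(1H)-one | C/C=C/[C@H]1[C@H]2C[C@@H](C)CC[C@@H]2C(C)=C[C@H]1C(=O)c1c(O)c(-c2ccc(OCc3ccccc3)cc2)c[nH]c1=O
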